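The C4(OH)–C5(H)–C6(O) aldol array that spans the cyclopentane and the cycloheptane is read as the product of a semipinacol shift. A cis-fused decalin 2,3-epoxy alcohol, whose p-menthane six-ring already holds C1–C5 together with C6, is treated with SnCl4, and the ring-fusion bond C1–C6 migrates to oxirane carbon C5. This one step contracts the six-ring to the cyclopentane C1–C5 as the last ring closure of the carbon skeleton (the same shift enlarges the methylcyclohexene to the cycloheptenone), sets C5 by inversion (trans fusion), leaves the oxirane oxygen as the C4 alcohol and makes C6 a ketone. The decalin is built from carvenone by asymmetric epoxidation, allylation, methallyl addition and ring-closing metathesis.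

Key step: step 6

Atom labels: the carotane numbering of the target is kept for all precursors. C1 is the angular methyl carbon, C2 and C3 the cyclopentane methylenes, C4 the isopropyl carbinol, C5 the ring-fusion CH, C6 the ester carbinol, C7 a CH2, C8 (methylated) and C9 the oxirane carbons, C10 a CH2.
Remark on the chemistry: the 8,9-oxirane is treated as functionality of the C8=C9 alkene and is installed after the bicyclic carbon skeleton is complete.

Step 1
Reactants: 1 (+)-dihydrocarvone (commercial mixture of isomers)
Product: 2 carvenone (racemic 6-methyl-3-(propan-2-yl)cyclohex-2-en-1-one)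
Conditions: 40% aq. H2SO4, 100 °C
Reagents that add atoms: none
Why: Acid-catalysed alkene isomerisation under thermodynamic control: stepwise proton shifts carry the isopropenyl double bond into conjugation with the ketone, and because the C4 stereocentre of 1 is erased and the methyl-bearing carbon stays epimerisable, the commercial isomer mixture can be used and 2 is racemic.

Step 2
Reactants: 2 carvenone
Product: 3 epoxy ketone (1S,6R)-3-methyl-6-(propan-2-yl)-7-oxabicyclo[4.1.0]heptan-2-one (both epimers at the methyl-bearing carbon)
Conditions: 9-amino-9-deoxy-epi-quinine·2CF3CO2H or its quinidine-derived pseudoenantiomer (10 mol %; the one that gives the (1S,6R)-oxirane), 50% aq. H2O2, 1,4-dioxane, 40 °C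
Reagents that add atoms: hydrogen peroxide, OO
Why: Asymmetric Weitz–Scheffer-type epoxidation of a cyclic enone under iminium catalysis by a cinchona primary amine salt: the chiral iminium ion directs conjugate addition of H2O2 to one face of C4 and the enamine closes the oxirane, which sets C4 and C5 under catalyst control, while the labile methyl-bearing carbon converges in step 3.

Step 3
Reactants: 3 epoxy ketone; 4 allyl bromide
Product: 6 quaternary epoxy ketone (1S,3R,6R)-3-methyl-6-(propan-2-yl)-3-(prop-2-en-1-yl)-7-oxabicyclo[4.1.0]heptan-2-one, via lithium enolate 5 (not isolated)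
Conditions: LDA, THF, −78 °C; then allyl bromide, DMPU, −78 → −30 °C
Reagents that add atoms: allyl bromide (compound 4), C=CCBr
Why: Enolate alkylation: the only enolate that can form is the fully substituted one at C1, and allyl bromide should enter anti to the oxirane oxygen (substrate control, as in alkylations of bicyclo[4.1.0]heptan-2-one enolates), which sets the quaternary centre C1 with methyl and oxirane oxygen on the same face.

Step 4
Reactants: 6 quaternary epoxy ketone; 7 2-methylallylmagnesium chloride
Product: 8 monocyclic epoxy alcohol (C6 hydroxyl, oxirane oxygen and C1 methyl on one face; allyl and 2-methylallyl on the other)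
Conditions: 7 (1.5 equiv), THF, −78 °C; then sat. aq. NH4Cl at −78 °C
Reagents that add atoms: 2-methylallylmagnesium chloride (compound 7), CC(=C)C[Mg]Cl
Why: 1,2-Addition of an allylic Grignard reagent to a 2,3-epoxycyclohexanone should occur anti to the oxirane oxygen and to the C1 methyl (substrate control), which gives the tertiary C6 alcohol cis to the oxirane and places the 2-methylallyl group cis to the allyl group.

Step 5
Reactants: 8 monocyclic epoxy alcohol
Product: 9 cis-decalin epoxy alcohol 3,4-epoxy-6,8a-dimethyl-3-(propan-2-yl)-1,2,3,4,4a,5,8,8a-octahydronaphthalen-4a-ol (4a-hydroxyl, oxirane oxygen and 8a-methyl all on one face)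
Conditions: second-generation Grubbs catalyst (5 mol %), CH2Cl2 (0.01 M), 40 °C
Reagents that add atoms: none
Why: Ring-closing metathesis of the allyl and 2-methylallyl groups held cis on adjacent fully substituted carbons closes the methylcyclohexene with loss of ethene; no stereocentre is formed, and the tertiary alcohol and the oxirane are tolerated.

Step 6
Reactants: 9 cis-decalin epoxy alcohol
Product: 10 ketol (3R,3aR,8aR)-3-hydroxy-6,8a-dimethyl-3-(propan-2-yl)-2,3,3a,5,8,8a-hexahydroazulen-4(1H)-one
Conditions: SnCl4 (1.1 equiv), CH2Cl2, −78 °C; sat. aq. NaHCO3 at −78 °C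
Reagents that add atoms: none
Why: SnCl4 binds the cis-disposed C6 hydroxyl and oxirane oxygen, the C5–O bond ionises and the ring-fusion bond C1–C6 shifts from the carbinol carbon C6 to C5 anti to the leaving oxygen while C6 becomes the carbonyl carbon. The closest known reaction type is the type 3 semipinacol rearrangement of 2,3-epoxy alcohols in its ring-contracting form (cis-2,3-epoxycyclohexanols to cis-2-hydroxycyclopentyl ketones), the epoxide counterpart of the sulfonate pinacol route from decalins to hydroazulenones. The cyclopentane C1–C5 is closed by this 1,2-alkyl shift, which forms the C1–C5 bond and expels C6 from the six-membered ring (ring contraction), and the same bond inserts C5 into the methylcyclohexene, which becomes the cycloheptenone (ring enlargement). C5 is the only new stereocentre and is set by inversion at the migration terminus, so that H5 ends trans to the angular methyl because the oxirane lies on the methyl face; C1 migrates with retention and the C4–O bond is never broken, so the C4 hydroxyl stays cis to the C5–C6 bond. The step needs migration of C1 and not of the ring methylene C7, and cleavage of the C5–O and not of the tertiary C4–O bond: the quaternary C1 has the higher migratory aptitude and leads to the fused product where C7 would give a bridged ketone, and only the C5–O bond is assisted by the push of the metal-bound carbinol oxygen. The low temperature and the cold bicarbonate quench should protect the tertiary aldol from retro-aldol cleavage and the non-conjugated enone from isomerisation.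

Step 7
Reactants: 10 ketol
Product: 11 jaeschkeanadiol (3R,3aS,4S,8aR)-6,8a-dimethyl-3-(propan-2-yl)-1,2,3,3a,4,5,8,8a-octahydroazulene-3,4-diol
Conditions: Me4NBH(OAc)3 (5 equiv), MeCN–AcOH (1:1), −30 → 0 °C
Reagents that add atoms: none
Why: Evans–Saksena hydroxyl-directed reduction: the C4 hydroxyl exchanges onto boron and delivers hydride intramolecularly to the face of the C6 carbonyl on which it sits (the face that the angular methyl shields from external hydride), which sets C6 as the 1,3-anti diol with H6 trans to H5.

Step 8
Reactants: 11 jaeschkeanadiol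
Product: 12 8α,9α-epoxyjaeschkeanadiol (oxirane across C8–C9 on the face of the C6 hydroxyl; anti to the angular methyl)
Conditions: VO(acac)2 (5 mol %), t-BuOOH (1.5 equiv), CH2Cl2, 0 °C → rt
Reagents that add atoms: tert-butyl hydroperoxide, CC(C)(C)OO
Why: Vanadium-catalysed hydroxyl-directed epoxidation: the homoallylic C6 hydroxyl delivers the peroxide oxygen to its own face of the C8=C9 alkene, the face also left open by the angular methyl, which sets C8 and C9.

Step 9
Reactants: 12 8α,9α-epoxyjaeschkeanadiol; 13 4-methoxybenzoyl chloride
Product: 14 CNP0235939.1 (8α,9α-epoxyjaeschkeanadiol 6-(4-methoxybenzoate))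
Conditions: Et3N, DMAP (0.2 equiv), CH2Cl2, 0 °C → rt
Reagents that add atoms: 4-methoxybenzoyl chloride (compound 13), COc1ccc(cc1)C(Cl)=O
Why: DMAP-catalysed acylation (nucleophilic acyl substitution) of the secondary C6 hydroxyl; the tertiary C4 hydroxyl is too hindered to compete and no stereocentre is touched.

Compound list
1 | (+)-dihydrocarvone, 2-methyl-5-(prop-1-en-2-yl)cyclohexan-1-one, commercial isomer mixture (stereocentres not carried on) | CC1CCC(CC1=O)C(C)=C | starting material
2 | carvenone, racemic 6-methyl-3-(propan-2-yl)cyclohex-2-en-1-one | CC(C)C1=CC(=O)C(C)CC1 | intermediate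
3 | (1S,6R)-3-methyl-6-(propan-2-yl)-7-oxabicyclo[4.1.0]heptan-2-one, both C3 epimers | CC(C)[C@@]12O[C@@H]1C(=O)C(C)CC2 | intermediate
4 | allyl bromide | C=CCBr | starting material
5 | lithium enolate of 3 | CC(C)[C@@]12O[C@@H]1C([O-])=C(C)CC2.[Li+] | intermediate
6 | (1S,3R,6R)-3-methyl-6-(propan-2-yl)-3-(prop-2-en-1-yl)-7-oxabicyclo[4.1.0]heptan-2-one | CC(C)[C@@]12O[C@@H]1C(=O)[C@@](C)(CC=C)CC2 | intermediate
7 | 2-methylallylmagnesium chloride | CC(=C)C[Mg]Cl | starting material
8 | 3-methyl-2-(2-methylprop-2-en-1-yl)-6-(propan-2-yl)-3-(prop-2-en-1-yl)-7-oxabicyclo[4.1.0]heptan-2-ol; hydroxyl, oxirane oxygen and C3 methyl on one face, both allylic chains on the other | CC(C)[C@@]12O[C@@H]1[C@@](O)(CC(C)=C)[C@@](C)(CC=C)CC2 | intermediate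
9 | cis-fused 3,4-epoxy-6,8a-dimethyl-3-(propan-2-yl)-1,2,3,4,4a,5,8,8a-octahydronaphthalen-4a-ol; hydroxyl, oxirane oxygen and angular methyl on one face | CC(C)[C@@]12O[C@@H]1[C@@]1(O)CC(C)=CC[C@@]1(C)CC2 | intermediate
10 | (3R,3aR,8aR)-3-hydroxy-6,8a-dimethyl-3-(propan-2-yl)-2,3,3a,5,8,8a-hexahydroazulen-4(1H)-one | CC1=CC[C@@]2(C)CC[C@@](O)(C(C)C)[C@@H]2C(=O)C1 | intermediate
11 | jaeschkeanadiol, (3R,3aS,4S,8aR)-6,8a-dimethyl-3-(propan-2-yl)-1,2,3,3a,4,5,8,8a-octahydroazulene-3,4-diol | CC1=CC[C@@]2(C)CC[C@@](O)(C(C)C)[C@@H]2[C@@H](O)C1 | intermediate
12 | 8α,9α-epoxyjaeschkeanadiol | O[C@H]1C[C@@]2(C)O[C@H]2C[C@@]2(C)CC[C@@](O)(C(C)C)[C@H]12 | intermediate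
13 | 4-methoxybenzoyl chloride | COc1ccc(cc1)C(Cl)=O | starting material
14 | CNP0235939.1, 8α,9α-epoxyjaeschkeanadiol 6-(4-methoxybenzoate) | COc1ccc(C(=O)O[C@H]2C[C@@]3(C)O[C@H]3C[C@@]3(C)CC[C@@](O)(C(C)C)[C@H]23)cc1 | target

Total step count: 9. Longest linear sequence: 9 steps (1 to 14).

Steps most likely to fail

Step 6. Ionisation at the tertiary oxirane carbon C4, migration of the ring methylene C7 in place of C1, or retro-aldol cleavage of the tin-bound aldolate may erode the rearrangement. The fallback sets out from 9 and comes back at 10. The free hydroxyl is taken out of play by silylation (Et3SiOTf, 2,6-lutidine, CH2Cl2, −78 °C), which should give the C6 triethylsilyl ether F1. The bulky, non-chelating Lewis acid MeAl(OAr)2 (MABR, Ar = 4-bromo-2,6-di-tert-butylphenyl; CH2Cl2, −78 °C) then activates only the oxirane. The silyloxy-bearing carbon releases the antiperiplanar C1, and silyl transfer to the new alkoxide should give the C4-O-triethylsilyl ketol F2, which cannot undergo retro-aldol cleavage. HF·pyridine in THF removes the silyl group to give 10.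

Step 3. Poor facial selectivity in the alkylation of the trisubstituted enolate (allyl entering syn to the oxirane) would give the C1 epimer. The fallback sets out from 3 and comes back at 6. O-Acylation of the enolate (LiHMDS, allyl chloroformate, THF, −78 °C) should give the allyl enol carbonate F3. Decarboxylative asymmetric allylic alkylation (Pd2(dba)3, tert-butyl phosphinooxazoline ligand of the sense that reinforces attack anti to the oxirane, THF, 25 °C) then transfers the allyl group to C1 under catalyst control and gives 6.

Step 2. Slow iminium formation with the α′-branched, β-isopropyl enone, or a mismatched substrate enantiomer, may give low conversion or low enantiomeric purity. The fallback sets out from 2 and comes back at 3. Corey–Bakshi–Shibata reduction (Me-CBS oxazaborolidine of the appropriate sense, catecholborane, toluene, −78 °C) should give the (1R)-allylic alcohol F4. Hydroxyl-directed epoxidation (VO(acac)2, t-BuOOH, CH2Cl2, 0 °C) should give the cis-epoxy alcohol F5, and Dess–Martin periodinane oxidation (CH2Cl2, NaHCO3) returns 3.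

Further compounds
F1 | step 6 | C6-O-triethylsilyl ether of epoxy alcohol 9 | CC(C)[C@@]12O[C@@H]1[C@@]1(O[Si](CC)(CC)CC)CC(C)=CC[C@@]1(C)CC2
F2 | step 6 | C4-O-triethylsilyl ether of ketol 10 | CC1=CC[C@@]2(C)CC[C@@](O[Si](CC)(CC)CC)(C(C)C)[C@@H]2C(=O)C1
F3 | step 3 | allyl enol carbonate of epoxy ketone 3 | CC(C)[C@@]12O[C@@H]1C(OC(=O)OCC=C)=C(C)CC2
F4 | step 2 | (1R)-6-methyl-3-(propan-2-yl)cyclohex-2-en-1-ol, both C6 epimers | CC(C)C1=C[C@H](O)C(C)CC1
F5 | step 2 | cis-epoxy alcohol, (1S,6R)-oxirane of 3 with the C2 hydroxyl cis to the oxirane oxygen | CC(C)[C@@]12O[C@@H]1[C@H](O)C(C)CC2
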